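**Assumption:** the target SMILES has no stereocentre or stereo-axis, so the compound is achiral and no enantiocontrol is needed.

**Retrosynthetic overview**
- The target comes from hydrolysis of the ring A methyl ester of a diaryl ether that already carries the free ring B acid.
- Key disconnection: the diaryl ether C–O bond between C2 of ring B and the 4-oxygen of ring A, formed by carboxylate-directed ortho-C–H aryloxylation of 2-heptyl-4-methoxybenzoic acid with methyl 6-heptyl-2,4-dihydroxybenzoate.
- Ring B acid comes from 4-methoxy-2-methylbenzoic acid and 1-bromohexane by lateral lithiation–alkylation.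
- Ring A ester comes from octanal via the enone, Michael–Claisen annulation with dimethyl malonate, then aromatisation.
- Ring order: ring A is the only ring built (closed in step 2, aromatised in step 3); ring B is bought as an arene; the two are joined in step 5.

**Route**

Step 1
Reactants: 1 octanal; 2 acetonylidene(triphenyl)phosphorane, Ph3P=CHC(O)CH3
Product: 3 (E)-undec-3-en-2-one
Conditions: toluene, 90 °C
Reagents that add atoms: none
Why: Wittig olefination of an unhindered aliphatic aldehyde with a stabilised acyl ylide is reliable and gives the (E)-enone, whose geometry is in any case lost in step 2.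

Step 2
Reactants: 3 (E)-undec-3-en-2-one; 4 dimethyl malonate
Product: 6 methyl 6-heptyl-2-hydroxy-4-oxocyclohex-2-ene-1-carboxylate, via Michael adduct 5 (not isolated)
Conditions: NaOMe (1.1 equiv), MeOH, reflux; then aq HCl, 0 °C
Reagents that add atoms: none
Why: Michael addition of the malonate anion to the enone followed by intramolecular Claisen condensation of the methyl ketone enolate onto one ester closes the ring A carbocycle with heptyl and ester in place (the classical olivetol-type annulation); the two new stereocentres are racemic and are erased in step 3.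

Step 3
Reactants: 6 methyl 6-heptyl-2-hydroxy-4-oxocyclohex-2-ene-1-carboxylate
Product: 8 methyl 6-heptyl-2,4-dihydroxybenzoate, via bromo dione ester 7 (not isolated)
Conditions: Br2 (1.0 equiv), DMF, 0 °C, then 80 °C
Reagents that add atoms: none
Why: Bromination–dehydrobromination of the cyclic 1,3-dione is the classical aromatisation of dihydroresorcylates, and holding the bath at 80 °C avoids the loss of the methoxycarbonyl group that sets in at higher temperature.

Step 4
Reactants: 9 4-methoxy-2-methylbenzoic acid; 10 1-bromohexane
Product: 12 2-heptyl-4-methoxybenzoic acid, via dilithio dianion 11 (not isolated)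
Conditions: LiN(i-Pr)2 (2.2 equiv), THF, −78 to 0 °C; then 10 (1.1 equiv), −78 °C to rt; aq HCl
Reagents that add atoms: none
Why: Lateral (benzylic) lithiation of an ortho-toluic acid with two equivalents of a lithium amide gives the carboxylate-stabilised benzylic dianion, which is alkylated at carbon by the primary bromide (dianion alkylation of toluic acids), while the amide base avoids ring lithiation and addition to the carboxylate.

Step 5
Reactants: 12 2-heptyl-4-methoxybenzoic acid; 8 methyl 6-heptyl-2,4-dihydroxybenzoate
Product: 13 2-heptyl-6-[3-heptyl-5-hydroxy-4-(methoxycarbonyl)phenoxy]-4-methoxybenzoic acid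
Conditions: 12 (1.0 equiv), 8 (1.5 equiv), Cu(OAc)2 (20 mol %), pyridine (40 mol %), K2CO3 (2.0 equiv), DMSO, O2 (1 atm), 110 °C; then aq HCl
Reagents that add atoms: none
Why: Proposed new method: copper-catalysed dehydrogenative ortho-C–H aryloxylation of a free benzoic acid in which the native carboxylate directs and is retained: the potassium carboxylate of 12 binds divalent copper through oxygen, acetate-assisted concerted metalation–deprotonation at the only free ortho C–H (C6) with oxidation by a second divalent copper centre gives a five-membered aryl–copper carboxylate metallacycle of trivalent copper that also carries the 4-phenoxide of 8 (the 2-OH stays locked in its hydrogen bond to the ester and is far less acidic), and C–O reductive elimination releases 13 and monovalent copper, which O2 reoxidises; the closest known reaction types are the copper-catalysed ortho-C–H aryloxylation of benzamides bearing an 8-aminoquinoline auxiliary with phenols under air and the copper/silver-mediated carboxylate-directed ortho-alkoxylation of benzoates that ends in protodecarboxylation, so the new elements are a phenol partner on a native carboxylate and a silver-free regime below 140 °C, without chelating nitrogen ligands, that should leave the CO2H in place.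

Step 6
Reactants: 13 2-heptyl-6-[3-heptyl-5-hydroxy-4-(methoxycarbonyl)phenoxy]-4-methoxybenzoic acid
Product: 14 2-(4-carboxy-3-heptyl-5-hydroxyphenoxy)-6-heptyl-4-methoxybenzoic acid
Conditions: KOH (6 equiv), DMSO/H2O (4:1), 80 °C; then 1 M HCl, 0 °C
Reagents that add atoms: potassium hydroxide, [K+].[OH-]
Why: Saponification (acyl–oxygen cleavage) of the hindered salicylate methyl ester with poorly solvated hydroxide in aqueous DMSO leaves the diaryl ether and the aryl methyl ether untouched, and cold acidification avoids decarboxylation of the 2-hydroxybenzoic acid.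

**Compound list**

1 | octanal | CCCCCCCC=O | starting material
2 | acetonylidene(triphenyl)phosphorane | CC(=O)C=P(c1ccccc1)(c1ccccc1)c1ccccc1 | starting material
3 | (E)-undec-3-en-2-one | CCCCCCC/C=C/C(C)=O | intermediate
4 | dimethyl malonate | COC(=O)CC(=O)OC | starting material
5 | dimethyl 2-(2-oxoundecan-4-yl)propanedioate (racemic, not isolated) | CCCCCCCC(CC(C)=O)C(C(=O)OC)C(=O)OC | intermediate
6 | methyl 6-heptyl-2-hydroxy-4-oxocyclohex-2-ene-1-carboxylate (racemic, diastereomer mixture) | CCCCCCCC1CC(=O)C=C(O)C1C(=O)OC | intermediate
7 | methyl 3-bromo-6-heptyl-2-hydroxy-4-oxocyclohex-2-ene-1-carboxylate (racemic, not isolated) | CCCCCCCC1CC(=O)C(Br)=C(O)C1C(=O)OC | intermediate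
8 | methyl 6-heptyl-2,4-dihydroxybenzoate | CCCCCCCc1cc(O)cc(O)c1C(=O)OC | intermediate
9 | 4-methoxy-2-methylbenzoic acid | Cc1cc(OC)ccc1C(=O)O | starting material
10 | 1-bromohexane | CCCCCCBr | starting material
11 | lithium 2-(lithiomethyl)-4-methoxybenzoate, the dilithio dianion of 9 (not isolated) | [Li+].[Li+].[CH2-]c1cc(OC)ccc1C(=O)[O-] | intermediate
12 | 2-heptyl-4-methoxybenzoic acid | CCCCCCCc1cc(OC)ccc1C(=O)O | intermediate
13 | 2-heptyl-6-[3-heptyl-5-hydroxy-4-(methoxycarbonyl)phenoxy]-4-methoxybenzoic acid | CCCCCCCc1cc(Oc2cc(OC)cc(CCCCCCC)c2C(=O)O)cc(O)c1C(=O)OC | intermediate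
14 | 2-(4-carboxy-3-heptyl-5-hydroxyphenoxy)-6-heptyl-4-methoxybenzoic acid | CCCCCCCc1cc(Oc2cc(OC)cc(CCCCCCC)c2C(=O)O)cc(O)c1C(=O)O | target

**Step count**
Total: 6 steps. Longest linear sequence: 5 steps (steps 1, 2, 3, 5, 6); step 4 is a one-step side branch.

**Three steps most likely to fail**

Step 5 (the proposed new C–H aryloxylation). The risks are weak direction by a monodentate carboxylate, oxidative self-coupling of the electron-rich phenol 8, and protodecarboxylation of the doubly ortho-substituted acid 13. The fallback uses only known chemistry, sets out from 8 and comes back to the route at 14.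
- Selective 4-O-methylation of 8 (MeI, K2CO3, acetone, reflux; the 2-OH is hydrogen-bonded) gives methyl 6-heptyl-2-hydroxy-4-methoxybenzoate F1.
- Triflation (Tf2O, pyridine, CH2Cl2, 0 °C) gives methyl 2-heptyl-4-methoxy-6-{[(trifluoromethyl)sulfonyl]oxy}benzoate F2.
- Palladium-catalysed C–O coupling of F2 with the 4-OH of a second portion of 8 (Pd(OAc)2, 2-di-tert-butylphosphino-2',4',6'-triisopropylbiphenyl, K3PO4, toluene, 100 °C) gives methyl 2-heptyl-6-[3-heptyl-5-hydroxy-4-(methoxycarbonyl)phenoxy]-4-methoxybenzoate F3.
- Saponification of both esters (KOH, DMSO/H2O, 100 °C, cold acidification; LiI in pyridine if the ring B ester lags) gives 14.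
- This fallback makes steps 4 to 6 unnecessary.

Step 6 (hydrolysis of the hindered, hydrogen-bonded ring A methyl ester). The risks are sluggish reaction and decarboxylation of the 2-hydroxy acid on work-up. The fallback changes the ester to one removed under neutral conditions; it sets out from 8 and comes back at 14.
- Saponification of 8 at this early, cheap stage (KOH, H2O/MeOH, reflux, cold acidification), where partial decarboxylation can be tolerated, gives 6-heptyl-2,4-dihydroxybenzoic acid F4.
- Carboxylate-selective benzylation (BnBr, KHCO3, DMF, rt) gives benzyl 6-heptyl-2,4-dihydroxybenzoate F5.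
- Coupling of F5 with 12 under the step 5 conditions gives 2-{4-[(benzyloxy)carbonyl]-3-heptyl-5-hydroxyphenoxy}-6-heptyl-4-methoxybenzoic acid F6.
- Hydrogenolysis (H2 at 1 atm, 10 wt % Pd/C, EtOAc, rt) gives 14 without base, acid or heat.

Step 4 (lateral lithiation–alkylation). The risks are incomplete dianion formation that leaves 9 to be separated from 12, competing ring lithiation next to the methoxy group, and double alkylation. The fallback builds the heptyl chain by benzylic bromination and copper-catalysed coupling; it sets out from 9 and 10 and comes back at 12.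
- Esterification of 9 (MeI, K2CO3, DMF, rt) gives methyl 4-methoxy-2-methylbenzoate F7.
- Radical benzylic bromination (N-bromosuccinimide, azobisisobutyronitrile, PhCF3, 80 °C) gives methyl 2-(bromomethyl)-4-methoxybenzoate F8.
- 10 is converted with Mg in THF into hexylmagnesium bromide F9.
- Coupling of F9 with F8 (Li2CuCl4, 3 mol %, THF, −78 to 0 °C) gives methyl 2-heptyl-4-methoxybenzoate F10.
- Hydrolysis of F10, an ester with only one ortho substituent (LiOH, THF/MeOH/H2O, 50 °C), gives 12.

**Further compounds**

F1 | step 5 | methyl 6-heptyl-2-hydroxy-4-methoxybenzoate | CCCCCCCc1cc(OC)cc(O)c1C(=O)OC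
F2 | step 5 | methyl 2-heptyl-4-methoxy-6-{[(trifluoromethyl)sulfonyl]oxy}benzoate | CCCCCCCc1cc(OC)cc(OS(=O)(=O)C(F)(F)F)c1C(=O)OC
F3 | step 5 | methyl 2-heptyl-6-[3-heptyl-5-hydroxy-4-(methoxycarbonyl)phenoxy]-4-methoxybenzoate | CCCCCCCc1cc(Oc2cc(OC)cc(CCCCCCC)c2C(=O)OC)cc(O)c1C(=O)OC
F4 | step 6 | 6-heptyl-2,4-dihydroxybenzoic acid | CCCCCCCc1cc(O)cc(O)c1C(=O)O
F5 | step 6 | benzyl 6-heptyl-2,4-dihydroxybenzoate | CCCCCCCc1cc(O)cc(O)c1C(=O)OCc1ccccc1
F6 | step 6 | 2-{4-[(benzyloxy)carbonyl]-3-heptyl-5-hydroxyphenoxy}-6-heptyl-4-methoxybenzoic acid | CCCCCCCc1cc(Oc2cc(OC)cc(CCCCCCC)c2C(=O)O)cc(O)c1C(=O)OCc1ccccc1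
F7 | step 4 | methyl 4-methoxy-2-methylbenzoate | Cc1cc(OC)ccc1C(=O)OC
F8 | step 4 | methyl 2-(bromomethyl)-4-methoxybenzoate | BrCc1cc(OC)ccc1C(=O)OC
F9 | step 4 | hexylmagnesium bromide | CCCCCC[Mg]Br
F10 | step 4 | methyl 2-heptyl-4-methoxybenzoate | CCCCCCCc1cc(OC)ccc1C(=O)OC
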